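## The problem

Ring positions are written with a lower-case ring letter and the atom number (a4 is carbon 4 of ring A), with rings A to G and atoms 1 to 6 taken in the order of the SMILES string.

The target is a linear chain of seven benzene rings joined only by six diaryl ether oxygens (a4–O–b1, b4–O–c1, c6–O–d1, d5–O–e1, e6–O–f1, f4–O–g1) and carrying eighteen free phenolic hydroxyls. There is no ring-to-ring carbon–carbon bond and no stereocentre, so nothing has to be controlled stereochemically; the whole task is regiocontrolled C–O bond formation between highly oxygenated arenes. Rings C and E are pentaoxygenated with a single ring hydrogen, ring D is 1,3,4,5-tetraoxygenated, rings B and F are 3,5-dihydroxy-1,4-dioxygenated, and rings A and G are the 2,4,6- and 3,4,5-trihydroxyphenyl caps. Five ether oxygens sit on a carbon flanked by two oxygen substituents (a4, b4, c6, e6, f4), where a phenol is a poor nucleophile for arylation and a halide is slow in metal-catalysed coupling. The free polyphenol, with its pyrogallol and phloroglucinol units, oxidises readily in air and base, so every hydroxyl has to travel masked and be released in the last operation under acidic, oxygen-free conditions. The feature that opens the end game is that b1 and g1 are each flanked by two ring hydrogens and lie para to an oxygen, which is the pattern of the carboxyl-bearing carbon of syringic and gallic acid, while their partners a4 and f4 are hindered phenol carbons; each terminal ether is therefore an aryl benzoate that has lost carbon monoxide. The internal hindered carbons b4, c6 and e6 lie para or ortho to a position that must end as carboxyl or oxygen (b1, c1, e1), so a formyl group there can activate them as electrophiles and then be converted.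

## Retrosynthesis

**25 to 24.** The eighteen O–H bonds of target 25 are traced back to the methyl ethers of per-O-methyl heptamer 24. Methyl is chosen because every monomer is available as its methyl ether and because it survives copper, peracid, hydrogenolysis and hot zerovalent nickel; benzyl ethers would be at risk in the last two. The forward reaction must cleave eighteen aryl methyl ethers without touching six diaryl ethers, which is what BBr3 does.

**24 to 23.** The two terminal ethers a4–O–b1 and f4–O–g1 are cut and one carbon monoxide is put back into each, giving diester 23. The neighbouring cuts are direct arylation of the two hindered phenols, or two more rounds of the formyl-activated substitution and peracid oxidation used for the inner rings. Against these, the ester cut brings both end rings in as intact catalogue compounds by acylation, needs no re-methylation, spares two peracid oxidations on large electron-rich oligomers, and settles both ends in one operation. It asks zerovalent nickel to insert into two acyl C–O bonds, lose carbon monoxide and reductively eliminate the C–O bond, which is beyond what has been shown for esters of such phenols. For that reason the formyl-based capping is held ready as the fallback.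

**23 to 18.** Diester 23 is unfolded by cutting its two ester C–O bonds in turn: the ring G acyl group goes back to acid chloride 22 and phenol 21, the f4 hydroxyl of 21 to its benzyl ether 20, and the ring A ester of 20 to 2,4,6-trimethoxyphenol 19 and pentamer acid 18. The two chain ends are thus told apart as a carboxylic acid at b1 and a benzyl-protected phenol at f4. The forward steps are two acylations of hindered phenols, which are easy at the acyl carbon, and one hydrogenolysis.

**18 to 15.** The b1 carboxyl comes from the formyl group of aldehyde 17, and the b4–O–c1 ether is cut to phenol 15 and 4-fluoro-3,5-dimethoxybenzaldehyde 16. The hindered carbon b4 is the electrophile, activated by the para formyl group, and the nucleophile is the c1 phenol with only one ortho substituent. The precursor is one ring shorter and the monomer is bought.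

**15 to 12.** Phenol 15 comes from aldehyde 13 by exchange of formyl for hydroxyl, and the c6–O–d1 ether is cut to phenol 12 and 2-bromo-3,4,5-trimethoxybenzaldehyde 5. The doubly flanked carbon c6 is again the electrophile and the ortho formyl group assists copper insertion; the d1 phenol has two free ortho positions. The formyl carbon is exactly c1, so its oxidation delivers the next nucleophile where it is needed.

**12 to 8.** Phenol 12 comes from aldehyde 10, and the d5–O–e1 ether is cut to phenol 8 and 3-bromo-4,5-dimethoxybenzaldehyde 9. This is the one junction where the formyl group is meta to the reacting carbon and cannot activate it, so an Ullmann coupling of an ordinary ortho-methoxy bromide is required. The reverse polarity would need a ring E electrophile with the wrong orientation of oxygens.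

**8 to 4.** Phenol 8 comes from aldehyde 6, and the e6–O–f1 ether is cut to phenol 4 and a second portion of 5. This is the same coupling as for ring C, with the unhindered f1 phenol as nucleophile.

**4 to 1.** Phenol 4 comes from benzyl ether 2 by the same formyl-to-hydroxyl exchange, and 2 from syringaldehyde 1. The benzyl group marks the future f4 hydroxyl through all basic, oxidative and copper-mediated steps.

## Roads not taken

**Alternative 1:** Ring E is built from a four-membered ring. Cyclobutenone A2, a 4-methoxy-4-(1-methoxyvinyl)cyclobutenone made from a squaric ester and carrying the aryloxy group of rings F and G on carbon 2, opens on heating to a vinylketene. This closes through the new e1–e2 bond and tautomerises to trimer phenol A1 with a free e1 hydroxyl.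
- Merits: the five oxygens of ring E are placed without any regiochemical question, and the hindered e6–O–f1 ether is made by addition–elimination on a squarate with no metal. At this one bond the route is gentler than the copper coupling of step 3 on a bromide with two ortho substituents.
- Weak points: A2 needs a regioselective addition of 1-methoxyvinyllithium to one of two similar carbonyls and O-methylation of a tertiary alkoxide. Ring C has the same pattern and would need a second full round on a much larger aryloxide. The f4–O–g1 and a4–O–b1 ethers are not addressed; they would have to exist beforehand or be made later by other means.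
- Comparison: the idea solves ring construction where the difficulty is ether construction. The chosen plan sets against its gentler e6 ether that 5 delivers the whole of ring E, and again ring C, in two operations from a catalogue compound.

**Alternative 2:** Ring D is formed last by a [3+3] condensation. Aminoacrolein A4 (rings A to C on the central carbon of a 3-(dimethylamino)acrolein) and ketone A5 (a 1-aryloxy-3-methoxyacetone with rings E to G) are joined under base through the d2–d3 and d5–d6 bonds, giving heptamer A3 with a free d4 hydroxyl.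
- Merits: it is by far the most convergent plan, joining two trimers of similar size, and the free d4 hydroxyl costs nothing since every oxygen ends as a hydroxyl. In convergence it is clearly better than the fifteen-step linear sequence chosen here.
- Weak points: both nucleophilic carbons of A5 are alpha-alkoxy ketone carbons of low acidity with no second activating group, so self-condensation of A5 and hydrolysis of A4 compete. The bulky aryloxy group on the central carbon of A4 is attached through the flanked c6 and shields both electrophilic ends. The two trimers still contain one hindered terminal ether and one pentaoxygenated ring each, which must be made by the methods of the chosen route.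
- Comparison: the chosen plan sets against the better convergence that every bond formation other than the key step is of an established type, and that a failure of the key step can be repaired at the end, while a failed annulation strands both trimers.

**Alternative 3:** Ring A is folded from a chain. Thioester A7, an S-tert-butyl 6-aryloxy-3,5-dioxohexanethioate carrying rings B to G, is deprotonated with LiN(iPr)2. The aryloxy-bearing carbon 6 attacks the thioester carbonyl to form the a4–a3 bond, and the trione aromatises to heptamer A6 with a free phloroglucinol ring A.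
- Merits: the hindered a4–O–b1 ether is made as a simple alkyl aryl ether of the unhindered b1 phenol, ring A needs no demethylation, and no new method is required at this end. In these respects it is better than the chosen plan.
- Weak points: the carbon that must attack is the least acidic of the three methylene groups and reacts only as part of a trianion. 3,5-Dioxo thioesters prefer to close through oxygen to 4-hydroxy-2-pyrones. The six-carbon chain has to be built on a hexamer and carried through strong base. The f4–O–g1 ether is left untouched.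
- Comparison: the chosen plan sets against it that one operation settles both chain ends and that ring A arrives as a bought phenol in a single acylation.

Key step: step 14

Remark on the chemistry: the target has no stereocentre and no configurationally stable axis, so all structures are written without stereodescriptors; 5, 9, 16, 19 and 22 are taken as catalogue compounds.

## Route

Step 1
Reactants: 1 syringaldehyde (4-hydroxy-3,5-dimethoxybenzaldehyde)
Product: 2 4-(benzyloxy)-3,5-dimethoxybenzaldehyde
Conditions: BnBr, K2CO3, DMF, 60 °C
Reagents that add atoms: benzyl bromide, BrCc1ccccc1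
Why: Williamson ether synthesis on the phenoxide; the benzyl ether withstands base, copper and peracid and is later removed by hydrogenolysis without harm to an aryl ester.

Step 2
Reactants: 2 4-(benzyloxy)-3,5-dimethoxybenzaldehyde
Product: 4 4-(benzyloxy)-3,5-dimethoxyphenol (ring F phenol), via aryl formate 3 (not isolated)
Conditions: mCPBA, CH2Cl2, 0 °C to rt; aqueous NaHCO3 wash; then K2CO3 (cat.), MeOH, rt
Reagents that add atoms: mCPBA (3-chloroperoxybenzoic acid), OOC(=O)c1cccc(Cl)c1
Why: Baeyer–Villiger oxidation in the Dakin sense; the electron-rich aryl group with its para oxygen migrates in preference to hydride, and the formate shields the new phenol from the peracid until mild methanolysis releases it.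

Step 3
Reactants: 4 4-(benzyloxy)-3,5-dimethoxyphenol; 5 2-bromo-3,4,5-trimethoxybenzaldehyde
Product: 6 2-[4-(benzyloxy)-3,5-dimethoxyphenoxy]-3,4,5-trimethoxybenzaldehyde (EF aldehyde)
Conditions: CuI (cat.), N,N-dimethylglycine hydrochloride (cat.), Cs2CO3, 1,4-dioxane, 100 °C
Reagents that add atoms: none
Why: Ullmann diaryl ether synthesis; the ortho formyl group lowers the barrier for copper insertion into the flanked C–Br bond, and the phenol has two free ortho positions, which forms the e6–O–f1 ether.

Step 4
Reactants: 6 EF aldehyde
Product: 8 2-[4-(benzyloxy)-3,5-dimethoxyphenoxy]-3,4,5-trimethoxyphenol (EF phenol), via EF formate 7 (not isolated)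
Conditions: mCPBA, CH2Cl2, 0 °C to rt; aqueous NaHCO3 wash; then K2CO3 (cat.), MeOH, rt
Reagents that add atoms: mCPBA (3-chloroperoxybenzoic acid), OOC(=O)c1cccc(Cl)c1
Why: Baeyer–Villiger oxidation in the Dakin sense; the ortho aryloxy and para methoxy groups make aryl migration strongly preferred, so the formyl carbon is replaced by the e1 hydroxyl.

Step 5
Reactants: 8 EF phenol; 9 3-bromo-4,5-dimethoxybenzaldehyde
Product: 10 3-{2-[4-(benzyloxy)-3,5-dimethoxyphenoxy]-3,4,5-trimethoxyphenoxy}-4,5-dimethoxybenzaldehyde (DEF aldehyde)
Conditions: CuI (cat.), N,N-dimethylglycine hydrochloride (cat.), Cs2CO3, 1,4-dioxane, 100 °C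
Reagents that add atoms: none
Why: Ullmann diaryl ether synthesis of a bromide with one ortho methoxy group and a meta formyl group, a long-used partner type for phenols; it forms the d5–O–e1 ether, the one junction that a formyl group cannot activate for substitution.

Step 6
Reactants: 10 DEF aldehyde
Product: 12 3-{2-[4-(benzyloxy)-3,5-dimethoxyphenoxy]-3,4,5-trimethoxyphenoxy}-4,5-dimethoxyphenol (DEF phenol), via DEF formate 11 (not isolated)
Conditions: mCPBA, CH2Cl2, 0 °C to rt; aqueous NaHCO3 wash; then K2CO3 (cat.), MeOH, rt
Reagents that add atoms: mCPBA (3-chloroperoxybenzoic acid), OOC(=O)c1cccc(Cl)c1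
Why: Baeyer–Villiger oxidation in the Dakin sense, here on a 3,4,5-trioxygenated benzaldehyde whose para methoxy group directs aryl migration; it gives the d1 phenol with two free ortho positions.

Step 7
Reactants: 12 DEF phenol; 5 2-bromo-3,4,5-trimethoxybenzaldehyde
Product: 13 2-(3-{2-[4-(benzyloxy)-3,5-dimethoxyphenoxy]-3,4,5-trimethoxyphenoxy}-4,5-dimethoxyphenoxy)-3,4,5-trimethoxybenzaldehyde (CDEF aldehyde)
Conditions: CuI (cat.), N,N-dimethylglycine hydrochloride (cat.), Cs2CO3, 1,4-dioxane, 100 °C
Reagents that add atoms: none
Why: Ullmann diaryl ether synthesis of the same kind as step 3, with the unhindered d1 phenol and the formyl-assisted bromide; it forms the c6–O–d1 ether.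

Step 8
Reactants: 13 CDEF aldehyde
Product: 15 2-(3-{2-[4-(benzyloxy)-3,5-dimethoxyphenoxy]-3,4,5-trimethoxyphenoxy}-4,5-dimethoxyphenoxy)-3,4,5-trimethoxyphenol (CDEF phenol), via CDEF formate 14 (not isolated)
Conditions: mCPBA, CH2Cl2, 0 °C to rt; aqueous NaHCO3 wash; then K2CO3 (cat.), MeOH, rt
Reagents that add atoms: mCPBA (3-chloroperoxybenzoic acid), OOC(=O)c1cccc(Cl)c1
Why: Baeyer–Villiger oxidation in the Dakin sense as in step 4; it converts the c1 formyl group into the c1 hydroxyl.

Step 9
Reactants: 15 CDEF phenol; 16 4-fluoro-3,5-dimethoxybenzaldehyde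
Product: 17 4-[2-(3-{2-[4-(benzyloxy)-3,5-dimethoxyphenoxy]-3,4,5-trimethoxyphenoxy}-4,5-dimethoxyphenoxy)-3,4,5-trimethoxyphenoxy]-3,5-dimethoxybenzaldehyde (BCDEF aldehyde)
Conditions: Cs2CO3, DMSO, 120 °C
Reagents that add atoms: none
Why: Nucleophilic aromatic substitution by addition–elimination; the para formyl group stabilises the Meisenheimer adduct and fluoride is the best leaving group, so the flanked carbon b4 is attacked by the phenoxide and the b4–O–c1 ether forms.

Step 10
Reactants: 17 BCDEF aldehyde
Product: 18 4-[2-(3-{2-[4-(benzyloxy)-3,5-dimethoxyphenoxy]-3,4,5-trimethoxyphenoxy}-4,5-dimethoxyphenoxy)-3,4,5-trimethoxyphenoxy]-3,5-dimethoxybenzoic acid (BCDEF acid)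
Conditions: NaClO2, NaH2PO4, 2-methyl-2-butene, t-BuOH/THF/H2O, rt
Reagents that add atoms: sodium chlorite, [Na+].[O-]Cl=O
Why: Pinnick oxidation; the alkene traps the hypochlorous acid that would otherwise chlorinate the electron-rich rings.

Step 11
Reactants: 18 BCDEF acid; 19 2,4,6-trimethoxyphenol
Product: 20 2,4,6-trimethoxyphenyl ester of acid 18, with the benzyl ether at f4 retained (ring A ester)
Conditions: DCC, DMAP (cat.), CH2Cl2, 0 °C to rt, argon
Reagents that add atoms: none
Why: Steglich esterification; the acyl pyridinium intermediate is reactive enough for a phenol with two ortho methoxy groups, because the crowding lies on the oxygen side and not at the unhindered acyl carbon.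

Step 12
Reactants: 20 ring A ester
Product: 21 2,4,6-trimethoxyphenyl ester with a free f4 hydroxyl (ring A ester phenol)
Conditions: H2 (1 atm), Pd/C, EtOAc/THF, rt
Reagents that add atoms: none
Why: Hydrogenolysis of the benzyl ether; aryl esters, methyl ethers and diaryl ethers are inert under these neutral conditions.

Step 13
Reactants: 21 ring A ester phenol; 22 3,4,5-trimethoxybenzoyl chloride
Product: 23 per-O-methyl diester: 2,4,6-trimethoxyphenyl ester at the ring B carboxyl and 3,4,5-trimethoxybenzoate at the f4 oxygen of the BCDEF pentamer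
Conditions: Et3N, DMAP (cat.), CH2Cl2, 0 °C to rt
Reagents that add atoms: none
Why: DMAP-catalysed acylation of a 2,6-dimethoxyphenol with an acid chloride; the acid chloride is far more electrophilic than the hindered aryl ester already present, so no ester exchange is expected.

Step 14
Reactants: 23 per-O-methyl diester
Product: 24 per-O-methyl heptamer (eighteen methyl ethers)
Conditions: Ni(cod)2 (40 mol%), 3,4-bis(dicyclohexylphosphino)thiophene (80 mol%), K3PO4, m-xylene, 160 °C, high dilution, slow argon sweep
Reagents that add atoms: none
Why: Proposed new method: zerovalent nickel carrying the chelating, electron-rich bisphosphine should insert into the acyl C–O bond of each aryl ester to give an acyl aryloxide complex of divalent nickel, the aryl group then shifts from the acyl carbon to nickel with release of carbon monoxide, and C–O reductive elimination from the aryl nickel aryloxide gives the diaryl ether and returns zerovalent nickel; the closest known reaction type is the nickel- or palladium-catalysed decarbonylative etherification of aryl esters of arene- and heteroarenecarboxylic acids, whose shown scope does not reach esters of electron-rich phenols with two ortho oxygens. The two events form the a4–O–b1 and f4–O–g1 bonds; no ring is closed and no stereocentre is formed. The step needs insertion at the acyl C–O bond in preference to the aryl C–O bond of the ester and to the methoxy and diaryl ether C–O bonds: the ortho methoxy pairs at a4 and f4 shield the aryl C–O bonds, the acyl carbons on b1 and g1 are flanked only by hydrogens, and insertion into a methyl ether is unproductive without a reductant or a transmetalating partner. It also needs loss of carbon monoxide and reductive elimination to outrun exchange of aryloxide between nickel centres, which would scramble the end rings; high dilution, a non-polar solvent and continuous removal of carbon monoxide are meant to secure this. The hindered, electron-rich aryloxides are expected to slow the insertion but to speed the C–O reductive elimination, which is why a higher loading and temperature than for simple esters are planned.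

Step 15
Reactants: 24 per-O-methyl heptamer
Product: 25 target heptamer with eighteen free hydroxyls (CNP0130704.0)
Conditions: BBr3 (excess), CH2Cl2, −78 °C to rt, argon; then degassed MeOH/H2O
Reagents that add atoms: none
Why: Lewis-acid ether cleavage; bromide attacks the methyl carbon of each boron-complexed aryl methyl ether, while diaryl ethers offer no such carbon and stay intact, and the acidic oxygen-free work-up protects the polyphenol.

## Compound list

1 | syringaldehyde (4-hydroxy-3,5-dimethoxybenzaldehyde) | COc1cc(C=O)cc(OC)c1O | starting material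
2 | 4-(benzyloxy)-3,5-dimethoxybenzaldehyde | COc1cc(C=O)cc(OC)c1OCc1ccccc1 | intermediate
3 | 4-(benzyloxy)-3,5-dimethoxyphenyl formate | COc1cc(OC=O)cc(OC)c1OCc1ccccc1 | intermediate
4 | 4-(benzyloxy)-3,5-dimethoxyphenol | COc1cc(O)cc(OC)c1OCc1ccccc1 | intermediate
5 | 2-bromo-3,4,5-trimethoxybenzaldehyde | COc1cc(C=O)c(Br)c(OC)c1OC | starting material
6 | EF aldehyde, 2-[4-(benzyloxy)-3,5-dimethoxyphenoxy]-3,4,5-trimethoxybenzaldehyde | COc1cc(C=O)c(Oc2cc(OC)c(OCc3ccccc3)c(OC)c2)c(OC)c1OC | intermediate
7 | EF formate, 2-[4-(benzyloxy)-3,5-dimethoxyphenoxy]-3,4,5-trimethoxyphenyl formate | COc1cc(OC=O)c(Oc2cc(OC)c(OCc3ccccc3)c(OC)c2)c(OC)c1OC | intermediate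
8 | EF phenol, 2-[4-(benzyloxy)-3,5-dimethoxyphenoxy]-3,4,5-trimethoxyphenol | COc1cc(O)c(Oc2cc(OC)c(OCc3ccccc3)c(OC)c2)c(OC)c1OC | intermediate
9 | 3-bromo-4,5-dimethoxybenzaldehyde | COc1cc(C=O)cc(Br)c1OC | starting material
10 | DEF aldehyde | COc1cc(C=O)cc(Oc2cc(OC)c(OC)c(OC)c2Oc2cc(OC)c(OCc3ccccc3)c(OC)c2)c1OC | intermediate
11 | DEF formate | COc1cc(OC=O)cc(Oc2cc(OC)c(OC)c(OC)c2Oc2cc(OC)c(OCc3ccccc3)c(OC)c2)c1OC | intermediate
12 | DEF phenol | COc1cc(O)cc(Oc2cc(OC)c(OC)c(OC)c2Oc2cc(OC)c(OCc3ccccc3)c(OC)c2)c1OC | intermediate
13 | CDEF aldehyde | COc1cc(C=O)c(Oc2cc(OC)c(OC)c(Oc3cc(OC)c(OC)c(OC)c3Oc3cc(OC)c(OCc4ccccc4)c(OC)c3)c2)c(OC)c1OC | intermediate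
14 | CDEF formate | COc1cc(OC=O)c(Oc2cc(OC)c(OC)c(Oc3cc(OC)c(OC)c(OC)c3Oc3cc(OC)c(OCc4ccccc4)c(OC)c3)c2)c(OC)c1OC | intermediate
15 | CDEF phenol | COc1cc(O)c(Oc2cc(OC)c(OC)c(Oc3cc(OC)c(OC)c(OC)c3Oc3cc(OC)c(OCc4ccccc4)c(OC)c3)c2)c(OC)c1OC | intermediate
16 | 4-fluoro-3,5-dimethoxybenzaldehyde | COc1cc(C=O)cc(OC)c1F | starting material
17 | BCDEF aldehyde (formyl at b1, benzyl ether at f4) | COc1cc(C=O)cc(OC)c1Oc1cc(OC)c(OC)c(OC)c1Oc1cc(OC)c(OC)c(Oc2cc(OC)c(OC)c(OC)c2Oc2cc(OC)c(OCc3ccccc3)c(OC)c2)c1 | intermediate
18 | BCDEF acid (carboxyl at b1, benzyl ether at f4) | COc1cc(C(=O)O)cc(OC)c1Oc1cc(OC)c(OC)c(OC)c1Oc1cc(OC)c(OC)c(Oc2cc(OC)c(OC)c(OC)c2Oc2cc(OC)c(OCc3ccccc3)c(OC)c2)c1 | intermediate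
19 | 2,4,6-trimethoxyphenol | COc1cc(OC)c(O)c(OC)c1 | starting material
20 | ring A ester: 2,4,6-trimethoxyphenyl ester of 18, benzyl ether at f4 | COc1cc(OC)c(OC(=O)c2cc(OC)c(Oc3cc(OC)c(OC)c(OC)c3Oc3cc(OC)c(OC)c(Oc4cc(OC)c(OC)c(OC)c4Oc4cc(OC)c(OCc5ccccc5)c(OC)c4)c3)c(OC)c2)c(OC)c1 | intermediate
21 | ring A ester phenol: 2,4,6-trimethoxyphenyl ester with free f4 hydroxyl | COc1cc(OC)c(OC(=O)c2cc(OC)c(Oc3cc(OC)c(OC)c(OC)c3Oc3cc(OC)c(OC)c(Oc4cc(OC)c(OC)c(OC)c4Oc4cc(OC)c(O)c(OC)c4)c3)c(OC)c2)c(OC)c1 | intermediate
22 | 3,4,5-trimethoxybenzoyl chloride | COc1cc(C(Cl)=O)cc(OC)c1OC | starting material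
23 | per-O-methyl diester (ring A aryl ester at the b1 carboxyl, ring G benzoate at the f4 oxygen) | COc1cc(OC)c(OC(=O)c2cc(OC)c(Oc3cc(OC)c(OC)c(OC)c3Oc3cc(OC)c(OC)c(Oc4cc(OC)c(OC)c(OC)c4Oc4cc(OC)c(OC(=O)c5cc(OC)c(OC)c(OC)c5)c(OC)c4)c3)c(OC)c2)c(OC)c1 | intermediate
24 | per-O-methyl heptamer (eighteen methyl ethers) | COc1cc(OC)c(Oc2cc(OC)c(Oc3cc(OC)c(OC)c(OC)c3Oc3cc(OC)c(OC)c(Oc4cc(OC)c(OC)c(OC)c4Oc4cc(OC)c(Oc5cc(OC)c(OC)c(OC)c5)c(OC)c4)c3)c(OC)c2)c(OC)c1 | intermediate
25 | target heptamer with eighteen hydroxyls (CNP0130704.0) | Oc1cc(O)c(Oc2cc(O)c(Oc3cc(O)c(O)c(O)c3Oc3cc(O)c(O)c(Oc4cc(O)c(O)c(O)c4Oc4cc(O)c(Oc5cc(O)c(O)c(O)c5)c(O)c4)c3)c(O)c2)c(O)c1 | target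

## Step count and risks

Total step count: 15. Longest linear sequence: 15 steps, from syringaldehyde 1 to 25.

**Step 14 (key step).** The most likely failure is that insertion of nickel into the acyl C–O bond of esters of such electron-rich, doubly flanked phenols is too slow. The catalyst would then decay, aryloxide would be exchanged between nickel centres so that the end rings scramble, or the esters would simply be cleaved by phosphate.
The fallback uses known chemistry and sets out from aldehyde 17. Baeyer–Villiger oxidation of 17 (mCPBA, then K2CO3/MeOH) leads through the pentamer formate F1 to the pentamer phenol F2 with a free b1 hydroxyl. Substitution of a further portion of 16 by F2 (Cs2CO3, DMSO) gives the hexamer aldehyde F3, in which the new ring is ring A with a formyl group at a1. A second Baeyer–Villiger oxidation leads through the hexamer formate F4 to the hexamer phenol F5, and methylation (MeI, K2CO3, acetone) gives the hexamer benzyl ether F6. Hydrogenolysis (H2, Pd/C) frees the f4 hydroxyl in the hexamer phenol F7. An Ullmann coupling of this hindered phenol with 5-iodo-1,2,3-trimethoxybenzene (CuI, picolinic acid, K3PO4, DMSO, 100 °C) comes back to the route at 24.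

**Step 3.** Copper insertion into a C–Br bond flanked by formyl and methoxy is slow, so reduction of the bromide and base-induced degradation of the aldehyde at 100 °C may outrun the coupling.
The fallback sets out from phenol 4 and couples it under the same copper catalysis with methyl 2-bromo-3,4,5-trimethoxybenzoate, whose ester is inert to base, giving the EF methyl ester F8. Reduction with LiAlH4 gives the EF benzyl alcohol F9, and MnO2 oxidation comes back to the route at 6.

**Step 7.** The same slow insertion applies, now with a larger and more valuable phenol, so incomplete conversion and loss of the bromide by reduction are the likely outcome.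
The fallback sets out from phenol 12 and couples it with methyl 2-bromo-3,4,5-trimethoxybenzoate to the CDEF methyl ester F10. LiAlH4 reduction gives the CDEF benzyl alcohol F11, and MnO2 oxidation comes back to the route at 13.

**Step 9.** The two methoxy groups beside the fluorine donate into the reacting carbon and crowd it, so attack by the ortho-substituted phenoxide may be too slow below the temperature at which the aldehyde and DMSO begin to decompose.
The fallback sets out from phenol 15 and replaces substitution by an Ullmann coupling with methyl 4-bromo-3,5-dimethoxybenzoate (CuI, picolinic acid, K3PO4, DMSO), giving the BCDEF methyl ester F12. Saponification (LiOH, THF/MeOH/H2O) comes back to the route at 18, so that step 10 is no longer needed.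

**Step 15.** With eighteen ethers, cleavage may stop short at the flanked methoxy groups, and the free pyrogallol and phloroglucinol rings may oxidise during work-up and chromatography, so that the free polyphenol cannot be purified.
The fallback sets out from 24. After the BBr3 treatment the crude polyphenol is not chromatographed but acetylated at once (Ac2O, pyridine) to the octadecaacetate F13, which is stable to air and silica and can be separated from partly methylated material. Deacetylation with degassed methanolic HCl under argon comes back to the route at 25.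

## Further compounds

F1 | step 14 | pentamer formate (formate at b1, benzyl ether at f4) | COc1cc(OC=O)cc(OC)c1Oc1cc(OC)c(OC)c(OC)c1Oc1cc(OC)c(OC)c(Oc2cc(OC)c(OC)c(OC)c2Oc2cc(OC)c(OCc3ccccc3)c(OC)c2)c1
F2 | step 14 | pentamer phenol (free b1 hydroxyl, benzyl ether at f4) | COc1cc(O)cc(OC)c1Oc1cc(OC)c(OC)c(OC)c1Oc1cc(OC)c(OC)c(Oc2cc(OC)c(OC)c(OC)c2Oc2cc(OC)c(OCc3ccccc3)c(OC)c2)c1
F3 | step 14 | hexamer aldehyde (formyl at a1, benzyl ether at f4) | COc1cc(C=O)cc(OC)c1Oc1cc(OC)c(Oc2cc(OC)c(OC)c(OC)c2Oc2cc(OC)c(OC)c(Oc3cc(OC)c(OC)c(OC)c3Oc3cc(OC)c(OCc4ccccc4)c(OC)c3)c2)c(OC)c1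
F4 | step 14 | hexamer formate (formate at a1, benzyl ether at f4) | COc1cc(OC=O)cc(OC)c1Oc1cc(OC)c(Oc2cc(OC)c(OC)c(OC)c2Oc2cc(OC)c(OC)c(Oc3cc(OC)c(OC)c(OC)c3Oc3cc(OC)c(OCc4ccccc4)c(OC)c3)c2)c(OC)c1
F5 | step 14 | hexamer phenol (free a1 hydroxyl, benzyl ether at f4) | COc1cc(O)cc(OC)c1Oc1cc(OC)c(Oc2cc(OC)c(OC)c(OC)c2Oc2cc(OC)c(OC)c(Oc3cc(OC)c(OC)c(OC)c3Oc3cc(OC)c(OCc4ccccc4)c(OC)c3)c2)c(OC)c1
F6 | step 14 | hexamer benzyl ether (rings A to F per-O-methyl, benzyl ether at f4) | COc1cc(OC)c(Oc2cc(OC)c(Oc3cc(OC)c(OC)c(OC)c3Oc3cc(OC)c(OC)c(Oc4cc(OC)c(OC)c(OC)c4Oc4cc(OC)c(OCc5ccccc5)c(OC)c4)c3)c(OC)c2)c(OC)c1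
F7 | step 14 | hexamer phenol (rings A to F per-O-methyl, free f4 hydroxyl) | COc1cc(OC)c(Oc2cc(OC)c(Oc3cc(OC)c(OC)c(OC)c3Oc3cc(OC)c(OC)c(Oc4cc(OC)c(OC)c(OC)c4Oc4cc(OC)c(O)c(OC)c4)c3)c(OC)c2)c(OC)c1
F8 | step 3 | EF methyl ester, methyl 2-[4-(benzyloxy)-3,5-dimethoxyphenoxy]-3,4,5-trimethoxybenzoate | COC(=O)c1cc(OC)c(OC)c(OC)c1Oc1cc(OC)c(OCc2ccccc2)c(OC)c1
F9 | step 3 | EF benzyl alcohol, {2-[4-(benzyloxy)-3,5-dimethoxyphenoxy]-3,4,5-trimethoxyphenyl}methanol | OCc1cc(OC)c(OC)c(OC)c1Oc1cc(OC)c(OCc2ccccc2)c(OC)c1
F10 | step 7 | CDEF methyl ester | COC(=O)c1cc(OC)c(OC)c(OC)c1Oc1cc(OC)c(OC)c(Oc2cc(OC)c(OC)c(OC)c2Oc2cc(OC)c(OCc3ccccc3)c(OC)c2)c1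
F11 | step 7 | CDEF benzyl alcohol | OCc1cc(OC)c(OC)c(OC)c1Oc1cc(OC)c(OC)c(Oc2cc(OC)c(OC)c(OC)c2Oc2cc(OC)c(OCc3ccccc3)c(OC)c2)c1
F12 | step 9 | BCDEF methyl ester (methyl ester of 18) | COC(=O)c1cc(OC)c(Oc2cc(OC)c(OC)c(OC)c2Oc2cc(OC)c(OC)c(Oc3cc(OC)c(OC)c(OC)c3Oc3cc(OC)c(OCc4ccccc4)c(OC)c3)c2)c(OC)c1
F13 | step 15 | octadecaacetate of the target | CC(=O)Oc1cc(OC(C)=O)c(Oc2cc(OC(C)=O)c(Oc3cc(OC(C)=O)c(OC(C)=O)c(OC(C)=O)c3Oc3cc(OC(C)=O)c(OC(C)=O)c(Oc4cc(OC(C)=O)c(OC(C)=O)c(OC(C)=O)c4Oc4cc(OC(C)=O)c(Oc5cc(OC(C)=O)c(OC(C)=O)c(OC(C)=O)c5)c(OC(C)=O)c4)c3)c(OC(C)=O)c2)c(OC(C)=O)c1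
A1 | alternative 1 | per-O-methyl EFG trimer phenol with free e1 hydroxyl | Oc1cc(OC)c(OC)c(OC)c1Oc1cc(OC)c(Oc2cc(OC)c(OC)c(OC)c2)c(OC)c1
A2 | alternative 1 | 3,4-dimethoxy-4-(1-methoxyvinyl)-2-(FG-aryloxy)cyclobut-2-enone | C=C(OC)C1(OC)C(OC)=C(Oc2cc(OC)c(Oc3cc(OC)c(OC)c(OC)c3)c(OC)c2)C1=O
A3 | alternative 2 | heptamer with seventeen methyl ethers and a free d4 hydroxyl | COc1cc(OC)c(Oc2cc(OC)c(Oc3cc(OC)c(OC)c(OC)c3Oc3cc(OC)c(O)c(Oc4cc(OC)c(OC)c(OC)c4Oc4cc(OC)c(Oc5cc(OC)c(OC)c(OC)c5)c(OC)c4)c3)c(OC)c2)c(OC)c1
A4 | alternative 2 | 2-(ABC-aryloxy)-3-(dimethylamino)acrolein | CN(C)C=C(C=O)Oc1c(OC)c(OC)c(OC)cc1Oc1c(OC)cc(Oc2c(OC)cc(OC)cc2OC)cc1OC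
A5 | alternative 2 | 1-(EFG-aryloxy)-3-methoxyacetone | COCC(=O)COc1cc(OC)c(OC)c(OC)c1Oc1cc(OC)c(Oc2cc(OC)c(OC)c(OC)c2)c(OC)c1
A6 | alternative 3 | heptamer with free phloroglucinol ring A and fifteen methyl ethers on rings B to G | Oc1cc(O)c(Oc2cc(OC)c(Oc3cc(OC)c(OC)c(OC)c3Oc3cc(OC)c(OC)c(Oc4cc(OC)c(OC)c(OC)c4Oc4cc(OC)c(Oc5cc(OC)c(OC)c(OC)c5)c(OC)c4)c3)c(OC)c2)c(O)c1
A7 | alternative 3 | S-tert-butyl 6-(BCDEFG-aryloxy)-3,5-dioxohexanethioate | CC(C)(C)SC(=O)CC(=O)CC(=O)COc1cc(OC)c(Oc2cc(OC)c(OC)c(OC)c2Oc2cc(OC)c(OC)c(Oc3cc(OC)c(OC)c(OC)c3Oc3cc(OC)c(Oc4cc(OC)c(OC)c(OC)c4)c(OC)c3)c2)c(OC)c1
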